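**Plan**

- Retrosynthesis: the enone Cα=Cβ bond is cut (Claisen–Schmidt), then the O1–C2 bond of the pyran (epoxide opening), then C8–C8a and C6–C7 of ring A (benzannulation). This leads to a 4-prenyl-3-alkoxycyclobutenone (C8a, C6, C5, C4a plus the prenyl chain) and a siloxyalkyne (C7, C8) carrying a ketal-masked acetyl group.
- Enabling feature: ring A (C4a, C5, C6, C7, C8, C8a; five substituents and C6–H) has oxygen on C5, C7 and C8a in a 1,3,5 array, and the C8a oxygen (O1) is flanked by the acyl carbon C8 and the alkyl carbon C4a. A cyclobutenone/siloxyalkyne benzannulation writes exactly this pattern, with the new hydroxyl as the only free one.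
- Forward order: ynol ether and cyclobutenone (steps 1–3), siloxyalkyne (steps 4–5), ring A (step 6), acetyl unmasking and O1 silylation (steps 7–8), epoxidation and pyran closure by O1 (steps 9–10), chalcone chain and deprotection (steps 11–13).
- Stereochemistry: C3 (S) is set by Shi epoxidation with the L-fructose-derived ketone (reagent control) and is kept because the pyran closes at the achiral tertiary carbon C2. The enone is E by thermodynamic control.
- O5 carries a 4-methoxybenzyl group so that it comes off at the end with dilute acid, without hydrogenation (enone) and without Lewis acids that could open the tertiary O1–C2 ether. The cyclobutenone is built by ketene/ynol ether cycloaddition because C4 alkylation would require an antiaromatic cyclobutenone dienolate.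

Key step: step 6

Assumption: 5-methylhex-4-enoic acid (6) and the L-fructose-derived Shi ketone are taken as purchased materials.

**Route**

Step 1
Reactants: 1 4-methoxybenzyl alcohol; 2 trichloroethylene
Product: 3 4-methoxybenzyl (E)-1,2-dichlorovinyl ether
Conditions: KH, THF, 0 °C; then 2, −50 °C → rt
Reagents that add atoms: none
Why: The potassium alkoxide adds anti to dichloroacetylene formed in situ from trichloroethylene (dichlorovinyl ether synthesis), which installs the two carbons that become C5 and C6 of ring A together with the acid-labile O5 protecting group.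

Step 2
Reactants: 3 4-methoxybenzyl (E)-1,2-dichlorovinyl ether
Product: 5 4-methoxybenzyl ethynyl ether, via lithium acetylide 4 (not isolated)
Conditions: n-BuLi (2.2 equiv), THF, −78 → −40 °C; then sat. aq NH4Cl, −78 °C; kept below 25 °C and used at once
Reagents that add atoms: none
Why: Elimination of HCl to the chloroalkynyl ether and chlorine–lithium exchange give acetylide 4, and cold protonation releases the terminal ynol ether (dichlorovinyl ether route to alkoxyacetylenes), which is not stored because benzylic ynol ethers rearrange sigmatropically on warming.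

Step 3
Reactants: 6 5-methylhex-4-enoic acid; 5 4-methoxybenzyl ethynyl ether
Product: 9 3-(4-methoxybenzyloxy)-4-(3-methylbut-2-enyl)cyclobut-2-en-1-one (racemic), via acid chloride 7 (not isolated), via prenylketene 8 (not isolated)
Conditions: (COCl)2, DMF (cat.), CH2Cl2, 0 °C → rt, evaporate; then slow addition to 5, Et3N, Et2O, 0 °C → rt
Reagents that add atoms: none
Why: Et3N dehydrochlorinates 7 to the aldoketene 8 in the presence of the ynol ether, and the [2+2] cycloaddition (ketene–alkoxyalkyne route to 3-alkoxycyclobutenones) is regioselective because the nucleophilic CH terminus of 5 bonds to the ketene carbonyl carbon, so the prenyl group ends on the sp3 carbon C4.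

Step 4
Reactants: 10 ethyl pyruvate
Product: 11 ethyl 2-methyl-1,3-dioxolane-2-carboxylate
Conditions: HOCH2CH2OH, TsOH·H2O (cat.), toluene, reflux, Dean–Stark
Reagents that add atoms: ethylene glycol, OCCO
Why: Acid-catalysed ketalisation of the electrophilic α-keto ester with azeotropic removal of water masks the future C8 acetyl carbonyl against the organolithium reagents of the next step.

Step 5
Reactants: 11 ethyl 2-methyl-1,3-dioxolane-2-carboxylate
Product: 14 2-methyl-2-[(triisopropylsilyloxy)ethynyl]-1,3-dioxolane, via lithium dibromoenolate 12 (not isolated), via lithium ynolate 13 (not isolated)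
Conditions: CH2Br2, LiTMP, THF, −78 °C; add 11; LiN(SiMe3)2; n-BuLi, −78 → 25 °C; then i-Pr3SiCl, −78 → 0 °C; work-up with aq NaHCO3, base-washed silica
Reagents that add atoms: dibromomethane, BrCBr; chlorotriisopropylsilane, CC(C)[Si](Cl)(C(C)C)C(C)C
Why: In this Kowalski ester homologation LiCHBr2 adds to the ester, enolate 12 undergoes bromine–lithium exchange and carbenoid 1,2-shift to ynolate 13, and the bulky silyl chloride traps 13 on oxygen to give the triisopropylsiloxyalkyne.

Step 6
Reactants: 9 3-(4-methoxybenzyloxy)-4-(3-methylbut-2-enyl)cyclobut-2-en-1-one; 14 2-methyl-2-[(triisopropylsilyloxy)ethynyl]-1,3-dioxolane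
Product: 19 3-(4-methoxybenzyloxy)-6-(2-methyl-1,3-dioxolan-2-yl)-2-(3-methylbut-2-enyl)-5-(triisopropylsilyloxy)phenol, via vinylketene 15 (not isolated), via vinylcyclobutenone 16 (not isolated), via dienylketene 17 (not isolated), via cyclohexadienone 18 (not isolated)
Conditions: 14 (1.3 equiv), toluene (0.2 M), 80 °C then 110 °C, sealed tube, base-washed glass
Reagents that add atoms: none
Why: Thermal 4π-electrocyclic opening of 9 (prenyl rotating outward) gives vinylketene 15, whose ketene unit adds across the ynol ether in a [2+2] cycloaddition to 16; a second 4π opening to dienylketene 17, 6π-electrocyclisation to 18 and tautomerisation deliver phenol 19, each stage being driven by release of ring strain and finally by aromatisation. This is the siloxyalkyne variant of the Danheiser benzannulation, for which 3-oxygenated cyclobutenones and triisopropylsiloxyalkynes are established partners. Ring A is closed by the thermal disrotatory 6π-electrocyclisation of 17, which re-forms the C4a–C8a bond after the new skeletal bonds C8–C8a and C6–C7 have been made in the cycloaddition. No stereocentre is created, and the C4 centre of racemic 9 is erased on aromatisation. The only selectivity needed is the regiochemistry of the ketene–alkyne cycloaddition, and polarity fixes it: the nucleophilic alkyne carbon remote from oxygen (the one bearing the ketal) bonds to the electrophilic ketene carbonyl carbon, so the new hydroxyl (future O1) ends between the masked acetyl group and the prenyl group, with the siloxy and 4-methoxybenzyloxy groups meta to it. The doubly ortho-substituted phenol should be too hindered to be acylated by remaining ketene.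

Step 7
Reactants: 19 3-(4-methoxybenzyloxy)-6-(2-methyl-1,3-dioxolan-2-yl)-2-(3-methylbut-2-enyl)-5-(triisopropylsilyloxy)phenol
Product: 20 1-[2-hydroxy-4-(4-methoxybenzyloxy)-3-(3-methylbut-2-enyl)-6-(triisopropylsilyloxy)phenyl]ethan-1-one
Conditions: 1 M HCl (aq), THF, 0 °C → rt
Reagents that add atoms: water, O
Why: Acid hydrolysis of the ketal, fast because the oxocarbenium ion is stabilised by the electron-rich ring, frees the acetyl group under conditions that should leave the aryl silyl ether, the 4-methoxybenzyl ether and the prenyl alkene untouched.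

Step 8
Reactants: 20 1-[2-hydroxy-4-(4-methoxybenzyloxy)-3-(3-methylbut-2-enyl)-6-(triisopropylsilyloxy)phenyl]ethan-1-one
Product: 21 1-[4-(4-methoxybenzyloxy)-3-(3-methylbut-2-enyl)-2,6-bis(triisopropylsilyloxy)phenyl]ethan-1-one
Conditions: i-Pr3SiOTf, 2,6-lutidine, CH2Cl2, −78 → 0 °C
Reagents that add atoms: triisopropylsilyl trifluoromethanesulfonate, CC(C)[Si](OS(=O)(=O)C(F)(F)F)(C(C)C)C(C)C
Why: Silylation of the chelated phenol with a silyl triflate and a hindered pyridine base protects O1, so that no phenoxide can be oxidised or attack the epoxide during the basic epoxidation that follows.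

Step 9
Reactants: 21 1-[4-(4-methoxybenzyloxy)-3-(3-methylbut-2-enyl)-2,6-bis(triisopropylsilyloxy)phenyl]ethan-1-one
Product: 22 1-[3-{[(2S)-3,3-dimethyloxiran-2-yl]methyl}-4-(4-methoxybenzyloxy)-2,6-bis(triisopropylsilyloxy)phenyl]ethan-1-one
Conditions: L-fructose-derived Shi ketone (0.3 equiv), KHSO5 (as 2KHSO5·KHSO4·K2SO4), K2CO3, Bu4NHSO4 (cat.), aq Na2B4O7 buffer, MeCN–CH2(OMe)2, 0 °C
Reagents that add atoms: potassium peroxymonosulfate, [K+].[O-]S(=O)(=O)OO
Why: Shi asymmetric epoxidation of the trisubstituted prenyl alkene by the chiral dioxirane passes through the spiro transition state and sets C3 as (S) under reagent control (the D-fructose-derived ketone gives the R epoxide of such alkenes), the electron-rich alkene reacting much faster than the fully protected arene.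

Step 10
Reactants: 22 1-[3-{[(2S)-3,3-dimethyloxiran-2-yl]methyl}-4-(4-methoxybenzyloxy)-2,6-bis(triisopropylsilyloxy)phenyl]ethan-1-one
Product: 24 1-[(3S)-3,7-dihydroxy-5-(4-methoxybenzyloxy)-2,2-dimethyl-3,4-dihydro-2H-chromen-8-yl]ethan-1-one, via epoxy diphenol 23 (not isolated)
Conditions: Bu4NF, AcOH (1:1), THF, 0 °C; then (±)-camphor-10-sulfonic acid (0.1 equiv), CH2Cl2, 0 °C
Reagents that add atoms: none
Why: Fluoride buffered with AcOH removes both aryl silyl ethers without forming a phenoxide, and Brønsted acid then triggers 6-endo opening of the epoxide by the C8a hydroxyl at the tertiary carbon (acid-catalysed endo-selective epoxide-opening cyclisation), so the C3–O bond and its (S) configuration are retained while O7 cannot reach the epoxide and O5 is blocked.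

Step 11
Reactants: 25 4-hydroxybenzaldehyde
Product: 26 4-(4-methoxybenzyloxy)benzaldehyde
Conditions: 4-MeOC6H4CH2Cl, K2CO3, DMF, rt
Reagents that add atoms: 4-methoxybenzyl chloride, COc1ccc(CCl)cc1
Why: Williamson ether synthesis on the acidic phenol gives the ring B hydroxyl the same acid-labile group as O5, so that no para-phenoxide slows the hydroxide-mediated condensation.

Step 12
Reactants: 24 1-[(3S)-3,7-dihydroxy-5-(4-methoxybenzyloxy)-2,2-dimethyl-3,4-dihydro-2H-chromen-8-yl]ethan-1-one; 26 4-(4-methoxybenzyloxy)benzaldehyde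
Product: 28 (2E)-1-[(3S)-3,7-dihydroxy-5-(4-methoxybenzyloxy)-2,2-dimethyl-3,4-dihydro-2H-chromen-8-yl]-3-[4-(4-methoxybenzyloxy)phenyl]prop-2-en-1-one, via aldol adduct 27 (not isolated)
Conditions: KOH (50% aq), EtOH, 0 °C → rt
Reagents that add atoms: none
Why: In this Claisen–Schmidt condensation the methyl ketone enolate adds to the non-enolisable aldehyde and aldol 27 loses water by E1cB elimination to the conjugated enone, formed as the E isomer under thermodynamic control, while the chelated C7 phenol is tolerated and C3 cannot epimerise.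

Step 13
Reactants: 28 (2E)-1-[(3S)-3,7-dihydroxy-5-(4-methoxybenzyloxy)-2,2-dimethyl-3,4-dihydro-2H-chromen-8-yl]-3-[4-(4-methoxybenzyloxy)phenyl]prop-2-en-1-one
Product: 29 (2E)-3-(4-hydroxyphenyl)-1-[(3S)-3,5,7-trihydroxy-2,2-dimethyl-3,4-dihydro-2H-chromen-8-yl]prop-2-en-1-one
Conditions: CF3CO2H (10% v/v), 1,3,5-trimethoxybenzene (10 equiv), CH2Cl2, 0 °C
Reagents that add atoms: none
Why: Dilute trifluoroacetic acid ionises both 4-methoxybenzyl aryl ethers (acidolysis with a cation scavenger), the excess 1,3,5-trimethoxybenzene should intercept the benzyl cation before it alkylates C6 of ring A, and the short cold exposure should leave the chromanol, the enone geometry and C3 untouched.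

**Compound list**

1 | 4-methoxybenzyl alcohol | COc1ccc(CO)cc1 | starting material
2 | trichloroethylene | ClC=C(Cl)Cl | starting material
3 | 4-methoxybenzyl (E)-1,2-dichlorovinyl ether | COc1ccc(CO/C(Cl)=C\Cl)cc1 | intermediate
4 | lithium (4-methoxybenzyloxy)acetylide | [Li]C#COCc1ccc(OC)cc1 | intermediate
5 | 4-methoxybenzyl ethynyl ether | C#COCc1ccc(OC)cc1 | intermediate
6 | 5-methylhex-4-enoic acid | CC(C)=CCCC(=O)O | starting material
7 | 5-methylhex-4-enoyl chloride | CC(C)=CCCC(=O)Cl | intermediate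
8 | (3-methylbut-2-enyl)ketene (5-methylhexa-1,4-dien-1-one) | CC(C)=CCC=C=O | intermediate
9 | 3-(4-methoxybenzyloxy)-4-(3-methylbut-2-enyl)cyclobut-2-en-1-one (racemic) | COc1ccc(COC2=CC(=O)C2CC=C(C)C)cc1 | intermediate
10 | ethyl pyruvate | CCOC(=O)C(C)=O | starting material
11 | ethyl 2-methyl-1,3-dioxolane-2-carboxylate | CCOC(=O)C1(C)OCCO1 | intermediate
12 | lithium 2,2-dibromo-1-(2-methyl-1,3-dioxolan-2-yl)ethenolate | [Li]OC(=C(Br)Br)C1(C)OCCO1 | intermediate
13 | lithium 2-(2-methyl-1,3-dioxolan-2-yl)ethynolate | [Li]OC#CC1(C)OCCO1 | intermediate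
14 | 2-methyl-2-[(triisopropylsilyloxy)ethynyl]-1,3-dioxolane | CC1(OCCO1)C#CO[Si](C(C)C)(C(C)C)C(C)C | intermediate
15 | (3Z)-3-(4-methoxybenzyloxy)-7-methylocta-1,3,6-trien-1-one | O=C=C/C(OCc1ccc(OC)cc1)=C/CC=C(C)C | intermediate
16 | 4-[(1Z)-1-(4-methoxybenzyloxy)-5-methylhexa-1,4-dienyl]-2-(2-methyl-1,3-dioxolan-2-yl)-3-(triisopropylsilyloxy)cyclobut-2-en-1-one (racemic) | O=C1C(C2(C)OCCO2)=C(O[Si](C(C)C)(C(C)C)C(C)C)C1/C(OCc3ccc(OC)cc3)=C/CC=C(C)C | intermediate
17 | (3E,5Z)-5-(4-methoxybenzyloxy)-9-methyl-2-(2-methyl-1,3-dioxolan-2-yl)-3-(triisopropylsilyloxy)deca-1,3,5,8-tetraen-1-one | O=C=C(C1(C)OCCO1)/C(O[Si](C(C)C)(C(C)C)C(C)C)=C\C(OCc2ccc(OC)cc2)=C\CC=C(C)C | intermediate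
18 | 5-(4-methoxybenzyloxy)-6-(3-methylbut-2-enyl)-2-(2-methyl-1,3-dioxolan-2-yl)-3-(triisopropylsilyloxy)cyclohexa-2,4-dien-1-one (racemic) | O=C1C(C2(C)OCCO2)=C(O[Si](C(C)C)(C(C)C)C(C)C)C=C(OCc3ccc(OC)cc3)C1CC=C(C)C | intermediate
19 | 3-(4-methoxybenzyloxy)-6-(2-methyl-1,3-dioxolan-2-yl)-2-(3-methylbut-2-enyl)-5-(triisopropylsilyloxy)phenol | CC1(OCCO1)c1c(O)c(CC=C(C)C)c(OCc2ccc(OC)cc2)cc1O[Si](C(C)C)(C(C)C)C(C)C | intermediate
20 | 1-[2-hydroxy-4-(4-methoxybenzyloxy)-3-(3-methylbut-2-enyl)-6-(triisopropylsilyloxy)phenyl]ethan-1-one | CC(=O)c1c(O)c(CC=C(C)C)c(OCc2ccc(OC)cc2)cc1O[Si](C(C)C)(C(C)C)C(C)C | intermediate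
21 | 1-[4-(4-methoxybenzyloxy)-3-(3-methylbut-2-enyl)-2,6-bis(triisopropylsilyloxy)phenyl]ethan-1-one | CC(=O)c1c(O[Si](C(C)C)(C(C)C)C(C)C)c(CC=C(C)C)c(OCc2ccc(OC)cc2)cc1O[Si](C(C)C)(C(C)C)C(C)C | intermediate
22 | 1-[3-{[(2S)-3,3-dimethyloxiran-2-yl]methyl}-4-(4-methoxybenzyloxy)-2,6-bis(triisopropylsilyloxy)phenyl]ethan-1-one | CC(=O)c1c(O[Si](C(C)C)(C(C)C)C(C)C)c(C[C@@H]2OC2(C)C)c(OCc3ccc(OC)cc3)cc1O[Si](C(C)C)(C(C)C)C(C)C | intermediate
23 | 1-[3-{[(2S)-3,3-dimethyloxiran-2-yl]methyl}-2,6-dihydroxy-4-(4-methoxybenzyloxy)phenyl]ethan-1-one | CC(=O)c1c(O)c(C[C@@H]2OC2(C)C)c(OCc3ccc(OC)cc3)cc1O | intermediate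
24 | 1-[(3S)-3,7-dihydroxy-5-(4-methoxybenzyloxy)-2,2-dimethyl-3,4-dihydro-2H-chromen-8-yl]ethan-1-one | CC1(C)Oc2c(c(OCc3ccc(OC)cc3)cc(O)c2C(C)=O)C[C@@H]1O | intermediate
25 | 4-hydroxybenzaldehyde | O=Cc1ccc(O)cc1 | starting material
26 | 4-(4-methoxybenzyloxy)benzaldehyde | COc1ccc(COc2ccc(C=O)cc2)cc1 | intermediate
27 | 1-[(3S)-3,7-dihydroxy-5-(4-methoxybenzyloxy)-2,2-dimethyl-3,4-dihydro-2H-chromen-8-yl]-3-hydroxy-3-[4-(4-methoxybenzyloxy)phenyl]propan-1-one (both carbinol epimers) | CC1(C)Oc2c(c(OCc3ccc(OC)cc3)cc(O)c2C(=O)CC(O)c4ccc(OCc5ccc(OC)cc5)cc4)C[C@@H]1O | intermediate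
28 | (2E)-1-[(3S)-3,7-dihydroxy-5-(4-methoxybenzyloxy)-2,2-dimethyl-3,4-dihydro-2H-chromen-8-yl]-3-[4-(4-methoxybenzyloxy)phenyl]prop-2-en-1-one | CC1(C)Oc2c(c(OCc3ccc(OC)cc3)cc(O)c2C(=O)/C=C/c4ccc(OCc5ccc(OC)cc5)cc4)C[C@@H]1O | intermediate
29 | (2E)-3-(4-hydroxyphenyl)-1-[(3S)-3,5,7-trihydroxy-2,2-dimethyl-3,4-dihydro-2H-chromen-8-yl]prop-2-en-1-one | CC1(C)Oc2c(c(O)cc(O)c2C(=O)/C=C/c2ccc(O)cc2)C[C@@H]1O | target

**Count and risks**

Total step count: 13. Longest linear sequence: 10 steps (1, 2, 3, 6, 7, 8, 9, 10, 12, 13).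

Steps most likely to fail:

1. Step 6. The cycloaddition of vinylketene 15 to the alkyne carbon that bears the quaternary, inductively deactivating ketal may be slow, so that ketene dimerisation and thermal or acid-induced decay of the ynol ether overtake the cascade. The fallback keeps the disconnection but puts the future C8 carbonyl at the alcohol oxidation level; it sets out from 9 and comes back at 21. Purchased ethyl 2-(tert-butyldimethylsilyloxy)propanoate (either enantiomer, the centre is erased later) would be homologated under the conditions of step 5 through lithium 1,1-dibromo-3-(tert-butyldimethylsilyloxy)but-1-en-2-olate F1 and lithium 3-(tert-butyldimethylsilyloxy)but-1-yn-1-olate F2 to tert-butyldimethyl{[4-(triisopropylsilyloxy)but-3-yn-2-yl]oxy}silane F3, whose reacting carbon bears only a secondary alkyl group. Heating F3 with 9 as in step 6 should run through 15, the vinylcyclobutenone F4, the dienylketene F5 and the cyclohexadienone F6 to 6-[1-(tert-butyldimethylsilyloxy)ethyl]-3-(4-methoxybenzyloxy)-2-(3-methylbut-2-enyl)-5-(triisopropylsilyloxy)phenol F7. Bu4NF in THF would remove both silyl groups to give 2-(1-hydroxyethyl)-5-(4-methoxybenzyloxy)-4-(3-methylbut-2-enyl)benzene-1,3-diol F8, which is oxidised without purification by MnO2 in CH2Cl2 to 1-[2,6-dihydroxy-4-(4-methoxybenzyloxy)-3-(3-methylbut-2-enyl)phenyl]ethan-1-one F9. Silylation of both phenols with i-Pr3SiOTf (2.4 equiv) and 2,6-lutidine gives 21.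

2. Step 5. Addition of LiCHBr2 to the hindered α,α-dioxygenated ester, or migration of the electron-poor ketal carbon in the carbenoid rearrangement, may fail, and the ynol ether may ionise at the propargylic ketal during work-up. The fallback makes the ynolate by oxidation of an acetylide; it sets out from 11 and comes back at 13. Reduction of 11 with i-Bu2AlH (toluene, −78 °C) should give 2-methyl-1,3-dioxolane-2-carbaldehyde F10, and Ohira–Bestmann homologation (dimethyl (1-diazo-2-oxopropyl)phosphonate, K2CO3, MeOH) 2-ethynyl-2-methyl-1,3-dioxolane F11. n-BuLi gives lithium (2-methyl-1,3-dioxolan-2-yl)acetylide F12, which LiOOt-Bu (THF, −78 → 0 °C) oxidises to ynolate 13; trapping with i-Pr3SiOTf then gives 14 as in step 5.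

3. Step 13. The 4-methoxybenzyl cation may alkylate the very nucleophilic C6 of ring A faster than the scavenger traps it, and the acid may start chalcone-to-flavanone cyclisation through the C7 hydroxyl. The fallback changes the protecting group before the chain is built; it sets out from 24 and comes back at 29. Hydrogenolysis of 24 (H2, Pd/C, EtOAc; no alkene is present at this stage) should give 1-[(3S)-3,5,7-trihydroxy-2,2-dimethyl-3,4-dihydro-2H-chromen-8-yl]ethan-1-one F13. MeOCH2Cl with K2CO3 in acetone protects only the non-chelated C5 phenol to give 1-[(3S)-3,7-dihydroxy-5-(methoxymethoxy)-2,2-dimethyl-3,4-dihydro-2H-chromen-8-yl]ethan-1-one F14. Claisen–Schmidt condensation with purchased 4-(methoxymethoxy)benzaldehyde (KOH, EtOH) passes through the aldol adduct F15 to the bis(methoxymethyl) chalcone F16, and HCl in MeOH at rt releases 29 with formaldehyde dimethyl acetal as the only by-product.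

**Further compounds**

F1 | step 6 | lithium 1,1-dibromo-3-(tert-butyldimethylsilyloxy)but-1-en-2-olate | [Li]OC(=C(Br)Br)C(C)O[Si](C)(C)C(C)(C)C
F2 | step 6 | lithium 3-(tert-butyldimethylsilyloxy)but-1-yn-1-olate | [Li]OC#CC(C)O[Si](C)(C)C(C)(C)C
F3 | step 6 | tert-butyldimethyl{[4-(triisopropylsilyloxy)but-3-yn-2-yl]oxy}silane | CC(O[Si](C)(C)C(C)(C)C)C#CO[Si](C(C)C)(C(C)C)C(C)C
F4 | step 6 | 2-[1-(tert-butyldimethylsilyloxy)ethyl]-4-[(1Z)-1-(4-methoxybenzyloxy)-5-methylhexa-1,4-dienyl]-3-(triisopropylsilyloxy)cyclobut-2-en-1-one | O=C1C(C(C)O[Si](C)(C)C(C)(C)C)=C(O[Si](C(C)C)(C(C)C)C(C)C)C1/C(OCc2ccc(OC)cc2)=C/CC=C(C)C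
F5 | step 6 | (3E,5Z)-2-[1-(tert-butyldimethylsilyloxy)ethyl]-5-(4-methoxybenzyloxy)-9-methyl-3-(triisopropylsilyloxy)deca-1,3,5,8-tetraen-1-one | O=C=C(C(C)O[Si](C)(C)C(C)(C)C)/C(O[Si](C(C)C)(C(C)C)C(C)C)=C\C(OCc1ccc(OC)cc1)=C\CC=C(C)C
F6 | step 6 | 2-[1-(tert-butyldimethylsilyloxy)ethyl]-5-(4-methoxybenzyloxy)-6-(3-methylbut-2-enyl)-3-(triisopropylsilyloxy)cyclohexa-2,4-dien-1-one | O=C1C(C(C)O[Si](C)(C)C(C)(C)C)=C(O[Si](C(C)C)(C(C)C)C(C)C)C=C(OCc2ccc(OC)cc2)C1CC=C(C)C
F7 | step 6 | 6-[1-(tert-butyldimethylsilyloxy)ethyl]-3-(4-methoxybenzyloxy)-2-(3-methylbut-2-enyl)-5-(triisopropylsilyloxy)phenol | CC(O[Si](C)(C)C(C)(C)C)c1c(O)c(CC=C(C)C)c(OCc2ccc(OC)cc2)cc1O[Si](C(C)C)(C(C)C)C(C)C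
F8 | step 6 | 2-(1-hydroxyethyl)-5-(4-methoxybenzyloxy)-4-(3-methylbut-2-enyl)benzene-1,3-diol | CC(O)c1c(O)c(CC=C(C)C)c(OCc2ccc(OC)cc2)cc1O
F9 | step 6 | 1-[2,6-dihydroxy-4-(4-methoxybenzyloxy)-3-(3-methylbut-2-enyl)phenyl]ethan-1-one | CC(=O)c1c(O)c(CC=C(C)C)c(OCc2ccc(OC)cc2)cc1O
F10 | step 5 | 2-methyl-1,3-dioxolane-2-carbaldehyde | CC1(C=O)OCCO1
F11 | step 5 | 2-ethynyl-2-methyl-1,3-dioxolane | C#CC1(C)OCCO1
F12 | step 5 | lithium (2-methyl-1,3-dioxolan-2-yl)acetylide | [Li]C#CC1(C)OCCO1
F13 | step 13 | 1-[(3S)-3,5,7-trihydroxy-2,2-dimethyl-3,4-dihydro-2H-chromen-8-yl]ethan-1-one | CC1(C)Oc2c(c(O)cc(O)c2C(C)=O)C[C@@H]1O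
F14 | step 13 | 1-[(3S)-3,7-dihydroxy-5-(methoxymethoxy)-2,2-dimethyl-3,4-dihydro-2H-chromen-8-yl]ethan-1-one | CC1(C)Oc2c(c(OCOC)cc(O)c2C(C)=O)C[C@@H]1O
F15 | step 13 | 1-[(3S)-3,7-dihydroxy-5-(methoxymethoxy)-2,2-dimethyl-3,4-dihydro-2H-chromen-8-yl]-3-hydroxy-3-[4-(methoxymethoxy)phenyl]propan-1-one (both carbinol epimers) | CC1(C)Oc2c(c(OCOC)cc(O)c2C(=O)CC(O)c3ccc(OCOC)cc3)C[C@@H]1O
F16 | step 13 | (2E)-1-[(3S)-3,7-dihydroxy-5-(methoxymethoxy)-2,2-dimethyl-3,4-dihydro-2H-chromen-8-yl]-3-[4-(methoxymethoxy)phenyl]prop-2-en-1-one | CC1(C)Oc2c(c(OCOC)cc(O)c2C(=O)/C=C/c3ccc(OCOC)cc3)C[C@@H]1O
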